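## Retrosynthetic overview

1. Feature: in ring A (the 2,6-dihydroxyphenyl ring), ring carbon C1' carries the ketone carbon C1 and lies between the oxygen-bearing carbons C2' and C6'. An acyl carbon and an oxygen on adjacent ring carbons, next to a carbon that already bears oxygen, is what results when a carboxylic acid adds across the strained triple bond of 3-methoxybenzyne.
2. Last disconnection: the three O–CH3 bonds of the trimethyl ether of the target (one on ring A, two on ring B).
3. Key disconnection: C1–C1' and O–C2' together, leading back to 9-(3,4-dimethoxyphenyl)nonanoic acid and 3-methoxy-2-(trimethylsilyl)phenyl triflate as the aryne source.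
4. The acid comes from a Wittig bond (C8=C9) between 3,4-dimethoxybenzaldehyde and the ylide of 8-bromooctanoic acid, then hydrogenation. The silyl triflate comes from carbamate-directed C2 silylation of 3-methoxyphenol, then exchange of carbamate for triflate.
5. No ring is formed at any stage. Rings A and B are both bought, and the target has no stereocentre.

Key step: step 7

Remark: a salt that arises from a numbered acid or phenol by proton transfer alone is counted under the number of the neutral compound. Alkene 13 is carried as a Z/E mixture because step 6 erases its geometry.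

## Route

Step 1
Reactants: 1 3-methoxyphenol
Product: 2 3-methoxyphenyl isopropylcarbamate
Conditions: i-PrNCO (1.5 equiv), Et3N (0.2 equiv), CH2Cl2, rt
Reagents that add atoms: isopropyl isocyanate, CC(C)N=C=O
Why: Base-catalysed carbamoylation (addition of the phenol O–H across the isocyanate C=N) should be clean because 1 has no other nucleophilic site, and it installs a strong ortho-directing group that can later be removed under mild base.

Step 2
Reactants: 2 3-methoxyphenyl isopropylcarbamate
Product: 6 3-methoxy-2-(trimethylsilyl)phenyl isopropylcarbamate, via N-TBS carbamate 3 (not isolated), via C2-lithio carbamate 4 (not isolated), via N-TBS C2-TMS carbamate 5 (not isolated)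
Conditions: TBSOTf, TMEDA, Et2O, 0 °C → rt; n-BuLi (2 equiv), TMEDA, −78 °C; TMSCl, −78 °C → rt; aq. NaHSO4
Reagents that add atoms: chlorotrimethylsilane, C[Si](C)(C)Cl; tert-butyldimethylsilyl triflate, CC(C)(C)[Si](C)(C)OS(=O)(=O)C(F)(F)F (its silyl group stays only in 3, 4, 5); n-butyllithium, [Li]CCCC (its lithium stays only in 4)
Why: In this directed ortho-metalation with in situ N-silyl protection, the N-TBS group blocks N–H deprotonation and isocyanate loss, n-BuLi/TMEDA removes the C2 proton between the carbamate and methoxy oxygens (cooperative direction), TMSCl traps the aryllithium at −78 °C before an anionic ortho-Fries shift can start, and the labile N–Si bond is hydrolysed in the work-up.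

Step 3
Reactants: 6 3-methoxy-2-(trimethylsilyl)phenyl isopropylcarbamate
Product: 8 3-methoxy-2-(trimethylsilyl)phenyl trifluoromethanesulfonate, via 3-methoxy-2-(trimethylsilyl)phenol 7 (not isolated)
Conditions: DBU, Et2NH, MeCN, 40 °C; then PhNTf2, rt
Reagents that add atoms: N-phenylbis(trifluoromethanesulfonimide), O=S(=O)(N(c1ccccc1)S(=O)(=O)C(F)(F)F)C(F)(F)F
Why: E1cB cleavage of the secondary carbamate (DBU removes N–H, the phenoxide leaves, Et2NH scavenges the isocyanate) is followed in the same flask by O-sulfonylation of the phenoxide with PhNTf2, so the sensitive ortho-silylphenol never has to be handled.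

Step 4
Reactants: 9 8-bromooctanoic acid
Product: 10 (7-carboxyheptyl)triphenylphosphonium bromide
Conditions: PPh3, MeCN, reflux
Reagents that add atoms: triphenylphosphine, c1ccc(cc1)P(c1ccccc1)c1ccccc1
Why: SN2 quaternisation of PPh3 by an unhindered primary bromide should proceed cleanly, and the free carboxylic acid is inert to it.

Step 5
Reactants: 10 (7-carboxyheptyl)triphenylphosphonium bromide, 11 3,4-dimethoxybenzaldehyde
Product: 13 9-(3,4-dimethoxyphenyl)non-8-enoic acid (Z/E mixture), via carboxylate ylide 12 (not isolated)
Conditions: KOtBu (2.2 equiv), THF, 0 °C; then 11, 0 °C → rt; aq. HCl work-up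
Reagents that add atoms: potassium tert-butoxide, CC(C)(C)[O-].[K+] (its potassium stays only in 12)
Why: In this Wittig olefination two equivalents of base give the carboxylate ylide, which condenses with the non-enolisable aromatic aldehyde, and the alkene geometry (Z expected to prevail) does not matter because step 6 removes it.

Step 6
Reactants: 13 9-(3,4-dimethoxyphenyl)non-8-enoic acid
Product: 14 9-(3,4-dimethoxyphenyl)nonanoic acid
Conditions: H2 (1 atm), Pd/C (10 wt% Pd on carbon), EtOAc, rt
Reagents that add atoms: none
Why: Heterogeneous catalytic hydrogenation saturates the disubstituted styrene-type alkene of both isomers and leaves the aryl methyl ethers and the carboxylic acid untouched.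

Step 7
Reactants: 14 9-(3,4-dimethoxyphenyl)nonanoic acid, 8 3-methoxy-2-(trimethylsilyl)phenyl trifluoromethanesulfonate
Product: 17 9-(3,4-dimethoxyphenyl)-1-(2-hydroxy-6-methoxyphenyl)nonan-1-one, via 3-methoxybenzyne 15 (not isolated), via ortho-cesio aryl ester 16 (not isolated)
Conditions: 8 (1.5 equiv), CsF (4 equiv), THF, 125 °C, sealed tube
Reagents that add atoms: cesium fluoride, [Cs+].[F-] (its cesium stays only in 16)
Why: Fluoride attacks silicon in 8 and triflate departs from the neighbouring carbon, which feeds 3-methoxybenzyne 15 into the mixture slowly and at low concentration. The carboxylate of 14 adds through oxygen to the aryne carbon meta to the methoxy group, because the distorted aryne is more electrophilic there and because the charge then develops on the carbon ortho to OMe, where the C–O dipole stabilises it (16). In aprotic THF at 125 °C the carbanion of 16 attacks its own ester carbonyl through a four-centre transition state and the acyl group moves from O to C, so the aryne has in effect inserted into the acyl C–O bond and the new C1–C1' and O–C2' bonds stand on adjacent ring carbons with C1' between OH and OMe. The closest known reaction type is this same fluoride-induced insertion of arynes into the C–O bond of carboxylic acids to give ortho-hydroxyaryl ketones, an intermolecular relative of the anionic ortho-Fries rearrangement, and aliphatic acids belong to its substrate class. No ring is closed and no stereocentre is created. The step needs regioselective addition to the unsymmetrical aryne, which the 3-methoxy group secures, and acyl transfer ahead of protonation of 16, which is favoured by the non-acidic solvent, by the excess CsF that holds 14 as its carboxylate and by the high temperature, while the hydrogen bond from the new phenol to the ketone lowers its tendency to be arylated by a second aryne.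

Step 8
Reactants: 17 9-(3,4-dimethoxyphenyl)-1-(2-hydroxy-6-methoxyphenyl)nonan-1-one
Product: 18 malabaricone C, 9-(3,4-dihydroxyphenyl)-1-(2,6-dihydroxyphenyl)nonan-1-one
Conditions: BBr3 (6 equiv), CH2Cl2, −78 °C → rt; then ice-water under argon
Reagents that add atoms: none
Why: In this Lewis-acid ether cleavage each aryl methyl ether binds BBr3 and loses its methyl group to bromide attack, the ether next to the ketone is helped by chelation, the aryl borates are hydrolysed on quench, and the saturated chain and the ketone are inert.

## Compound list

1 | 3-methoxyphenol | COc1cccc(O)c1 | starting material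
2 | 3-methoxyphenyl isopropylcarbamate | COc1cccc(OC(=O)NC(C)C)c1 | intermediate
3 | 3-methoxyphenyl N-(tert-butyldimethylsilyl)-N-isopropylcarbamate (in flask, step 2) | COc1cccc(OC(=O)N(C(C)C)[Si](C)(C)C(C)(C)C)c1 | intermediate
4 | 2-lithio-3-methoxyphenyl N-(tert-butyldimethylsilyl)-N-isopropylcarbamate (in flask, step 2) | COc1cccc(OC(=O)N(C(C)C)[Si](C)(C)C(C)(C)C)c1[Li] | intermediate
5 | 3-methoxy-2-(trimethylsilyl)phenyl N-(tert-butyldimethylsilyl)-N-isopropylcarbamate (in flask, step 2) | COc1cccc(OC(=O)N(C(C)C)[Si](C)(C)C(C)(C)C)c1[Si](C)(C)C | intermediate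
6 | 3-methoxy-2-(trimethylsilyl)phenyl isopropylcarbamate | COc1cccc(OC(=O)NC(C)C)c1[Si](C)(C)C | intermediate
7 | 3-methoxy-2-(trimethylsilyl)phenol (in flask, step 3) | COc1cccc(O)c1[Si](C)(C)C | intermediate
8 | 3-methoxy-2-(trimethylsilyl)phenyl trifluoromethanesulfonate | COc1cccc(OS(=O)(=O)C(F)(F)F)c1[Si](C)(C)C | intermediate
9 | 8-bromooctanoic acid | OC(=O)CCCCCCCBr | starting material
10 | (7-carboxyheptyl)triphenylphosphonium bromide | OC(=O)CCCCCCC[P+](c1ccccc1)(c1ccccc1)c1ccccc1.[Br-] | intermediate
11 | 3,4-dimethoxybenzaldehyde | COc1ccc(C=O)cc1OC | starting material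
12 | potassium 8-(triphenyl-λ5-phosphanylidene)octanoate (in flask, step 5) | [K+].[O-]C(=O)CCCCCCC=P(c1ccccc1)(c1ccccc1)c1ccccc1 | intermediate
13 | 9-(3,4-dimethoxyphenyl)non-8-enoic acid (Z/E mixture, geometry not specified) | COc1ccc(C=CCCCCCCC(=O)O)cc1OC | intermediate
14 | 9-(3,4-dimethoxyphenyl)nonanoic acid | COc1ccc(CCCCCCCCC(=O)O)cc1OC | intermediate
15 | 3-methoxybenzyne, 1-methoxy-2,3-didehydrobenzene (in flask, step 7) | COC1=CC=CC#C1 | intermediate
16 | 2-cesio-3-methoxyphenyl 9-(3,4-dimethoxyphenyl)nonanoate (in flask, step 7) | COc1ccc(CCCCCCCCC(=O)Oc2cccc(OC)c2[Cs])cc1OC | intermediate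
17 | 9-(3,4-dimethoxyphenyl)-1-(2-hydroxy-6-methoxyphenyl)nonan-1-one | COc1ccc(CCCCCCCCC(=O)c2c(O)cccc2OC)cc1OC | intermediate
18 | malabaricone C, 9-(3,4-dihydroxyphenyl)-1-(2,6-dihydroxyphenyl)nonan-1-one | O=C(CCCCCCCCc1ccc(O)c(O)c1)c1c(O)cccc1O | target

## Step count

Total step count: 8.
Longest linear sequence: 5 steps. Both branches are equally long: steps 1, 2, 3, 7, 8 or steps 4, 5, 6, 7, 8.

## Steps most likely to fail

1. Step 7 (key step).
- What may go wrong: the aryl anion may be protonated before the acyl shift, so the sequence stops at O-arylation. The product phenoxide may be arylated by a second aryne. Regiocontrol may erode at 125 °C.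
- Fallback: ring A enters as a nucleophile instead of an aryne, by directed lithiation and Weinreb ketone synthesis. It sets out from 14 and comes back at 18.
- Acid 14 is coupled with MeNH(OMe)·HCl (EDC·HCl, Et3N, CH2Cl2) to give 9-(3,4-dimethoxyphenyl)-N-methoxy-N-methylnonanamide F1. 1,3-Dimethoxybenzene is lithiated between its two oxygens (n-BuLi, THF, 0 °C → rt) to give 2,6-dimethoxyphenyllithium F2. F2 adds to F1 (−78 → 0 °C), and collapse of the chelate on quench should give 1-(2,6-dimethoxyphenyl)-9-(3,4-dimethoxyphenyl)nonan-1-one F3. F3 takes the place of 17 under the conditions of step 8, with more BBr3 for the fourth ether, and the route is rejoined at 18.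

2. Step 2.
- What may go wrong: incomplete N-silylation would let n-BuLi remove the N–H, and the carbamate would then collapse with loss of isocyanate. The acyl group of the lithiated species may migrate before silylation. The aryl–silicon bond, flanked by two oxygen substituents, may be lost in the acidic work-up.
- Fallback: acetal-directed lithiation, with bromine as a placeholder, then a retro-Brook silyl shift. The directing group has no N–H and no carbonyl. The fallback sets out from 1, bypasses steps 2 and 3, and comes back at 8.
- Phenol 1 is protected (MOMCl, i-Pr2NEt, CH2Cl2) as 1-methoxy-3-(methoxymethoxy)benzene F4. n-BuLi (THF, 0 °C) lithiates the position between the two oxygens, and 1,2-dibromoethane (−78 °C) gives 2-bromo-1-methoxy-3-(methoxymethoxy)benzene F5. HCl in MeOH frees 2-bromo-3-methoxyphenol F6, and HMDS (THF, reflux) gives (2-bromo-3-methoxyphenoxy)trimethylsilane F7.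
- n-BuLi (THF, −100 → −78 °C) then effects bromine–lithium exchange and silicon moves from oxygen to the carbanion. The lithium salt of 7 is trapped at once with Tf2O to give 8 without meeting a proton source.

3. Step 8.
- What may go wrong: ether cleavage may be incomplete. The Lewis acid may strip the acyl group from the electron-rich ring A. The catechol may oxidise in air during the aqueous work-up of a very polar tetraphenol.
- Fallback: a change of protecting-group plan, with benzyl in place of methyl and a neutral hydrogenolysis as the last step. It sets out from 10 and comes back at 18.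
- Commercial 3-(benzyloxy)phenol is taken through the operations of steps 1 to 3. This gives in turn 3-(benzyloxy)phenyl isopropylcarbamate F8, 3-(benzyloxy)-2-(trimethylsilyl)phenyl isopropylcarbamate F9 and 3-(benzyloxy)-2-(trimethylsilyl)phenyl trifluoromethanesulfonate F10.
- Ylide 12, made from 10 as in step 5, is condensed with commercial 3,4-bis(benzyloxy)benzaldehyde to give 9-[3,4-bis(benzyloxy)phenyl]non-8-enoic acid F11. Its alkene is reduced with diimide (TsNHNH2, NaOAc, THF/H2O, reflux), which spares benzyl ethers, to give 9-[3,4-bis(benzyloxy)phenyl]nonanoic acid F12.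
- F12 and F10 under the conditions of step 7 should give 1-[2-(benzyloxy)-6-hydroxyphenyl]-9-[3,4-bis(benzyloxy)phenyl]nonan-1-one F13, because the benzyloxy group directs as the methoxy group does. H2, Pd/C, EtOAc/MeOH, rt then removes the three benzyl groups to give 18.

## Further compounds

F1 | step 7 | 9-(3,4-dimethoxyphenyl)-N-methoxy-N-methylnonanamide | COc1ccc(CCCCCCCCC(=O)N(C)OC)cc1OC
F2 | step 7 | 2,6-dimethoxyphenyllithium | COc1cccc(OC)c1[Li]
F3 | step 7 | 1-(2,6-dimethoxyphenyl)-9-(3,4-dimethoxyphenyl)nonan-1-one | COc1ccc(CCCCCCCCC(=O)c2c(OC)cccc2OC)cc1OC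
F4 | step 2 | 1-methoxy-3-(methoxymethoxy)benzene | COCOc1cccc(OC)c1
F5 | step 2 | 2-bromo-1-methoxy-3-(methoxymethoxy)benzene | COCOc1cccc(OC)c1Br
F6 | step 2 | 2-bromo-3-methoxyphenol | COc1cccc(O)c1Br
F7 | step 2 | (2-bromo-3-methoxyphenoxy)trimethylsilane | COc1cccc(O[Si](C)(C)C)c1Br
F8 | step 8 | 3-(benzyloxy)phenyl isopropylcarbamate | CC(C)NC(=O)Oc1cccc(OCc2ccccc2)c1
F9 | step 8 | 3-(benzyloxy)-2-(trimethylsilyl)phenyl isopropylcarbamate | CC(C)NC(=O)Oc1cccc(OCc2ccccc2)c1[Si](C)(C)C
F10 | step 8 | 3-(benzyloxy)-2-(trimethylsilyl)phenyl trifluoromethanesulfonate | C[Si](C)(C)c1c(OCc2ccccc2)cccc1OS(=O)(=O)C(F)(F)F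
F11 | step 8 | 9-[3,4-bis(benzyloxy)phenyl]non-8-enoic acid (Z/E mixture) | OC(=O)CCCCCCC=Cc1ccc(OCc2ccccc2)c(OCc2ccccc2)c1
F12 | step 8 | 9-[3,4-bis(benzyloxy)phenyl]nonanoic acid | OC(=O)CCCCCCCCc1ccc(OCc2ccccc2)c(OCc2ccccc2)c1
F13 | step 8 | 1-[2-(benzyloxy)-6-hydroxyphenyl]-9-[3,4-bis(benzyloxy)phenyl]nonan-1-one | O=C(CCCCCCCCc1ccc(OCc2ccccc2)c(OCc2ccccc2)c1)c1c(O)cccc1OCc1ccccc1
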